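**Retrosynthetic overview**
1. Target 22 is an 8,6''-linked biflavone. The last step uses BCl3 to remove three isopropyl ethers and the carbonyl-chelated C5'' methyl ether from 21, and leaves the C7'' and C4' methyl ethers in place.
2. Ring C of unit 2 is made last. An acetyl group is placed on C4a'' of the trialkoxyaryl ring, the benzyl-masked oxygen on C8a'' (para to the biaryl bond) is freed, and chalcone formation followed by I2/DMSO oxidation closes O1''–C2''.
3. Ring C of unit 1 is cut at C3–C4 and O1–C2. This leads to salicylaldehyde 10 and aroyl sulfoxonium ylide 14, which are joined under [Cp*RhCl2]2 (trivalent rhodium).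
4. Structural feature used: in ring A of unit 1, C8a (which carries O1) lies between C8, taken up by the C8–C6'' biaryl bond, and C4a. A phenol on C8a therefore has only one open ortho carbon, so phenol-directed formylation can only reach C4a. The same phenol later guides rhodium to the formyl C–H bond and closes the pyranone.
5. The C8–C6'' bond comes from ortho-arylation of 3,5-diisopropoxyphenol 2 with aryllead triacetate 8. Rings A and B of both units are bought, ring C of unit 1 forms in step 8, and ring C of unit 2 forms in step 12.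

Key step: step 8

Assumption: the target SMILES gives no descriptor for the hindered C8–C6'' axis, so the biaryl is made as the racemate. There is no stereocentre, and the only defined stereo element on the way is the E alkene of chalcone 20.

**Step 1**
Reactants: 1 phloroglucinol
Product: 2 3,5-diisopropoxyphenol
Conditions: 2-bromopropane (2.2 equiv), K2CO3 (2.2 equiv), DMF, 60 °C; chromatography
Reagents that add atoms: 2-bromopropane CC(C)Br
Why: In this Williamson etherification with about two equivalents of a secondary bromide, O-alkylation should outrun C-alkylation and give the diether as the main part of a mono/di/tri ether mixture that silica gel separates by the number of free hydroxyls, the monoether being recyclable.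

**Step 2**
Reactants: 3 4-bromo-3,5-dimethoxyphenol
Product: 4 5-(benzyloxy)-2-bromo-1,3-dimethoxybenzene
Conditions: BnBr, K2CO3, acetone, reflux
Reagents that add atoms: benzyl bromide BrCc1ccccc1
Why: Williamson benzylation of the only phenol marks the oxygen para to bromine, the future O1'', with a group that can later be removed without touching methyl or isopropyl ethers.

**Step 3**
Reactants: 4 5-(benzyloxy)-2-bromo-1,3-dimethoxybenzene
Product: 7 [4-(benzyloxy)-2,6-dimethoxyphenyl]boronic acid, via 4-(benzyloxy)-2,6-dimethoxyphenyllithium 5 (not isolated), via lithium aryltriisopropoxyborate 6 (not isolated)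
Conditions: n-BuLi, THF, −78 °C; B(OiPr)3, −78 °C to rt; cold 1 M HCl, short contact
Reagents that add atoms: triisopropyl borate CC(C)OB(OC(C)C)OC(C)C; water O; n-butyllithium [Li]CCCC (lithium of 5 and 6)
Why: Bromine–lithium exchange at −78 °C is faster than benzylic deprotonation, the aryllithium flanked by two methoxy groups is trapped by the borate, and brief cold hydrolysis should free the boronic acid before protodeboronation sets in (lithiation–borylation).

**Step 4**
Reactants: 7 [4-(benzyloxy)-2,6-dimethoxyphenyl]boronic acid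
Product: 8 [4-(benzyloxy)-2,6-dimethoxyphenyl]lead triacetate
Conditions: Pb(OAc)4 (1.0 equiv), Hg(OAc)2 (10 mol %), CHCl3, 40 °C then rt; filtration, crystallisation
Reagents that add atoms: lead tetraacetate CC(=O)O[Pb](OC(C)=O)(OC(C)=O)OC(C)=O
Why: In this boron-to-lead transmetalation relayed by divalent mercury, ipso exchange at C–B should outrun direct plumbation of the ring C–H bonds when only one equivalent of Pb(OAc)4 is used, and isolating 8 keeps free tetravalent lead oxidant away from the phenol of the next step.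

**Step 5**
Reactants: 2 3,5-diisopropoxyphenol (1.5–2 equiv); 8 [4-(benzyloxy)-2,6-dimethoxyphenyl]lead triacetate
Product: 9 2-[4-(benzyloxy)-2,6-dimethoxyphenyl]-3,5-diisopropoxyphenol
Conditions: pyridine (3 equiv), CHCl3, 40–60 °C
Reagents that add atoms: none
Why: In the Pinhey arylation the phenol replaces an acetate on tetravalent lead and ligand coupling hands the aryl group to an ortho carbon only, the two ortho carbons of 2 being equivalent and the para carbon out of reach, while excess phenol holds back a second arylation.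

**Step 6**
Reactants: 9 2-[4-(benzyloxy)-2,6-dimethoxyphenyl]-3,5-diisopropoxyphenol
Product: 10 3-[4-(benzyloxy)-2,6-dimethoxyphenyl]-2-hydroxy-4,6-diisopropoxybenzaldehyde
Conditions: MgCl2 (3 equiv), Et3N (6 equiv), (CH2O)n (10 equiv), MeCN, reflux; 1 M HCl
Reagents that add atoms: paraformaldehyde, reacting as formaldehyde C=O
Why: In the Casnati–Skattebøl ortho-formylation the magnesium phenoxide delivers formaldehyde through a chelate to an ortho carbon, only one of which is open in 9, a second formaldehyde takes up hydride to give the aldehyde, and the phenol-free trialkoxyaryl ring is not addressed.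

**Step 7**
Reactants: 11 trimethylsulfoxonium iodide (3 equiv); 12 4-methoxybenzoyl chloride
Product: 14 dimethylsulfoxonium 2-(4-methoxyphenyl)-2-oxoethylide, via dimethylsulfoxonium methylide 13 (not isolated)
Conditions: KOtBu (3 equiv), THF, reflux; then 12, 0 °C to rt
Reagents that add atoms: none
Why: In this C-acylation of the Corey–Chaykovsky methylide a further equivalent of methylide removes the acidic proton of the first adduct and should leave the carbonyl-stabilised, bench-stable ylide.

**Step 8**
Reactants: 10 3-[4-(benzyloxy)-2,6-dimethoxyphenyl]-2-hydroxy-4,6-diisopropoxybenzaldehyde; 14 dimethylsulfoxonium 2-(4-methoxyphenyl)-2-oxoethylide (1.5–2 equiv)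
Product: 16 8-[4-(benzyloxy)-2,6-dimethoxyphenyl]-5,7-diisopropoxy-2-(4-methoxyphenyl)chromen-4-one, via 1,3-diketone 15 (not isolated)
Conditions: [Cp*RhCl2]2 (5 mol %), AgSbF6 (20 mol %), NaOAc (0.5 equiv), PivOH (1 equiv), DCE, 100 °C, Ar; then TsOH·H2O (20 mol %), 80 °C if 15 persists
Reagents that add atoms: none
Why: Acetate-assisted exchange places the C8a phenoxide of 10 on Cp*Rh (trivalent rhodium), and concerted metalation–deprotonation of the neighbouring formyl C–H bond gives a five-membered acyl rhodacycle (Rh, O, C8a, C4a, C4). The ylide carbon of 14 binds, dimethyl sulfoxide leaves, and migration of the acyl group onto the resulting rhodium carbene makes C3–C4; protonolysis by PivOH then frees diketone 15 and the catalyst, so no external oxidant meets the electron-rich biaryl. Ring C closes by 6-exo-trig addition of the C8a hydroxyl to the aroyl carbonyl (O1–C2) and loss of water, driven by formation of the conjugated 4-pyranone. The closest known reaction type is the Cp*Rh-catalysed annulation of salicylaldehydes with aroyl sulfoxonium ylides to flavones, applied here to a 3-aryl-4,6-dialkoxy substrate. The step needs formyl over aryl C–H selectivity and closure through the oxygen next to the biaryl bond: 10 holds only one free phenol, the C5 oxygen is capped as an isopropyl ether, and the product carbonyl finds its peri position C5 blocked, so further C–H functionalisation is shut off. No stereocentre is formed, and the axis is not yet stereogenic because the 4-benzyloxy-2,6-dimethoxyphenyl ring is symmetric about it.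

**Step 9**
Reactants: 16 8-[4-(benzyloxy)-2,6-dimethoxyphenyl]-5,7-diisopropoxy-2-(4-methoxyphenyl)chromen-4-one
Product: 17 8-[3-acetyl-4-(benzyloxy)-2,6-dimethoxyphenyl]-5,7-diisopropoxy-2-(4-methoxyphenyl)chromen-4-one (racemic about the axis)
Conditions: AcOH (3 equiv), (CF3CO)2O (4 equiv), CH2Cl2, 0 °C to rt
Reagents that add atoms: acetic acid CC(=O)O
Why: Friedel–Crafts acylation with acetyl trifluoroacetate made in the flask needs no chelating metal halide, so the ethers should survive, and it should attack only the phloroglucinol-triether ring because rings A and B of unit 1 are deactivated by the acid-bound pyranone, the two open positions being enantiotopic so that the axis arises as a racemate and the acetyl sits between the methoxy and benzyloxy groups (future C4a'').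

**Step 10**
Reactants: 17 8-[3-acetyl-4-(benzyloxy)-2,6-dimethoxyphenyl]-5,7-diisopropoxy-2-(4-methoxyphenyl)chromen-4-one
Product: 18 8-(3-acetyl-4-hydroxy-2,6-dimethoxyphenyl)-5,7-diisopropoxy-2-(4-methoxyphenyl)chromen-4-one
Conditions: H2 (1 atm), 10 % Pd/C, EtOAc–EtOH, rt
Reagents that add atoms: none
Why: Catalytic hydrogenolysis removes the only benzyl ether under neutral conditions that should leave the flavone double bond, the hindered aryl ketone and the alkyl ethers alone, so that the oxygen para to the biaryl bond becomes the single free hydroxyl beside the acetyl group.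

**Step 11**
Reactants: 18 8-(3-acetyl-4-hydroxy-2,6-dimethoxyphenyl)-5,7-diisopropoxy-2-(4-methoxyphenyl)chromen-4-one; 19 4-isopropoxybenzaldehyde
Product: 20 8-{4-hydroxy-3-[(E)-3-(4-isopropoxyphenyl)prop-2-enoyl]-2,6-dimethoxyphenyl}-5,7-diisopropoxy-2-(4-methoxyphenyl)chromen-4-one
Conditions: KOH (10 equiv), EtOH, rt; 1 M HCl
Reagents that add atoms: none
Why: Claisen–Schmidt condensation of a 2-hydroxy-6-methoxyacetophenone with a non-enolisable aldehyde gives the E enone by E1cB loss of water under thermodynamic control, and the donor-rich flavone of unit 1 should resist hydroxide at room temperature and could in any case reclose only through its single C8a oxygen.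

**Step 12**
Reactants: 20 8-{4-hydroxy-3-[(E)-3-(4-isopropoxyphenyl)prop-2-enoyl]-2,6-dimethoxyphenyl}-5,7-diisopropoxy-2-(4-methoxyphenyl)chromen-4-one
Product: 21 8-[2-(4-isopropoxyphenyl)-5,7-dimethoxy-4-oxochromen-6-yl]-5,7-diisopropoxy-2-(4-methoxyphenyl)chromen-4-one
Conditions: I2 (10 mol %), DMSO, 120 °C; aq Na2S2O3
Reagents that add atoms: none
Why: In the iodine-catalysed oxidative cyclisation of a 2'-hydroxychalcone, with DMSO as terminal oxidant, the only free hydroxyl is the one on C8a'', so O1''–C2'' closure must give the 6''-linked flavone, and the catalytic iodine charge limits ring iodination and ether loss.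

**Step 13**
Reactants: 21 8-[2-(4-isopropoxyphenyl)-5,7-dimethoxy-4-oxochromen-6-yl]-5,7-diisopropoxy-2-(4-methoxyphenyl)chromen-4-one
Product: 22 target, 5,7-dihydroxy-8-[5-hydroxy-2-(4-hydroxyphenyl)-7-methoxy-4-oxochromen-6-yl]-2-(4-methoxyphenyl)chromen-4-one
Conditions: BCl3 (1 M in CH2Cl2, 12 equiv), CH2Cl2, −78 °C to rt; MeOH, then 1 M HCl
Reagents that add atoms: none
Why: In this Lewis-acid ether cleavage BCl3 opens secondary isopropyl aryl ethers and, through chelation to the C4'' carbonyl, the peri C5'' methyl ether, whereas the unchelated C7'' and C4' methyl ethers should persist at or below room temperature.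

**Compound list**
1 | phloroglucinol | Oc1cc(O)cc(O)c1 | starting material
2 | 3,5-diisopropoxyphenol | CC(C)Oc1cc(O)cc(OC(C)C)c1 | intermediate
3 | 4-bromo-3,5-dimethoxyphenol | COc1cc(O)cc(OC)c1Br | starting material
4 | 5-(benzyloxy)-2-bromo-1,3-dimethoxybenzene | COc1cc(OCc2ccccc2)cc(OC)c1Br | intermediate
5 | 4-(benzyloxy)-2,6-dimethoxyphenyllithium (not isolated) | [Li]c1c(OC)cc(OCc2ccccc2)cc1OC | intermediate
6 | lithium [4-(benzyloxy)-2,6-dimethoxyphenyl]triisopropoxyborate (not isolated) | [Li+].CC(C)O[B-](OC(C)C)(OC(C)C)c1c(OC)cc(OCc2ccccc2)cc1OC | intermediate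
7 | [4-(benzyloxy)-2,6-dimethoxyphenyl]boronic acid | COc1cc(OCc2ccccc2)cc(OC)c1B(O)O | intermediate
8 | [4-(benzyloxy)-2,6-dimethoxyphenyl]lead triacetate | COc1cc(OCc2ccccc2)cc(OC)c1[Pb](OC(C)=O)(OC(C)=O)OC(C)=O | intermediate
9 | 2-[4-(benzyloxy)-2,6-dimethoxyphenyl]-3,5-diisopropoxyphenol | CC(C)Oc1cc(O)c(-c2c(OC)cc(OCc3ccccc3)cc2OC)c(OC(C)C)c1 | intermediate
10 | 3-[4-(benzyloxy)-2,6-dimethoxyphenyl]-2-hydroxy-4,6-diisopropoxybenzaldehyde | CC(C)Oc1cc(OC(C)C)c(-c2c(OC)cc(OCc3ccccc3)cc2OC)c(O)c1C=O | intermediate
11 | trimethylsulfoxonium iodide | C[S+](C)(C)=O.[I-] | starting material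
12 | 4-methoxybenzoyl chloride | COc1ccc(C(=O)Cl)cc1 | starting material
13 | dimethylsulfoxonium methylide (not isolated) | C=S(C)(C)=O | intermediate
14 | dimethylsulfoxonium 2-(4-methoxyphenyl)-2-oxoethylide | COc1ccc(C(=O)C=S(C)(C)=O)cc1 | intermediate
15 | 1-{3-[4-(benzyloxy)-2,6-dimethoxyphenyl]-2-hydroxy-4,6-diisopropoxyphenyl}-3-(4-methoxyphenyl)propane-1,3-dione (not isolated) | COc1ccc(C(=O)CC(=O)c2c(O)c(-c3c(OC)cc(OCc4ccccc4)cc3OC)c(OC(C)C)cc2OC(C)C)cc1 | intermediate
16 | 8-[4-(benzyloxy)-2,6-dimethoxyphenyl]-5,7-diisopropoxy-2-(4-methoxyphenyl)chromen-4-one | COc1ccc(-c2cc(=O)c3c(OC(C)C)cc(OC(C)C)c(-c4c(OC)cc(OCc5ccccc5)cc4OC)c3o2)cc1 | intermediate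
17 | 8-[3-acetyl-4-(benzyloxy)-2,6-dimethoxyphenyl]-5,7-diisopropoxy-2-(4-methoxyphenyl)chromen-4-one (racemic axis) | COc1ccc(-c2cc(=O)c3c(OC(C)C)cc(OC(C)C)c(-c4c(OC)c(C(C)=O)c(OCc5ccccc5)cc4OC)c3o2)cc1 | intermediate
18 | 8-(3-acetyl-4-hydroxy-2,6-dimethoxyphenyl)-5,7-diisopropoxy-2-(4-methoxyphenyl)chromen-4-one (racemic axis) | COc1ccc(-c2cc(=O)c3c(OC(C)C)cc(OC(C)C)c(-c4c(OC)c(C(C)=O)c(O)cc4OC)c3o2)cc1 | intermediate
19 | 4-isopropoxybenzaldehyde | CC(C)Oc1ccc(C=O)cc1 | starting material
20 | 8-{4-hydroxy-3-[(E)-3-(4-isopropoxyphenyl)prop-2-enoyl]-2,6-dimethoxyphenyl}-5,7-diisopropoxy-2-(4-methoxyphenyl)chromen-4-one (racemic axis) | COc1ccc(-c2cc(=O)c3c(OC(C)C)cc(OC(C)C)c(-c4c(OC)c(C(=O)/C=C/c5ccc(OC(C)C)cc5)c(O)cc4OC)c3o2)cc1 | intermediate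
21 | 8-[2-(4-isopropoxyphenyl)-5,7-dimethoxy-4-oxochromen-6-yl]-5,7-diisopropoxy-2-(4-methoxyphenyl)chromen-4-one (racemic axis) | COc1ccc(-c2cc(=O)c3c(OC(C)C)cc(OC(C)C)c(-c4c(OC)cc5oc(-c6ccc(OC(C)C)cc6)cc(=O)c5c4OC)c3o2)cc1 | intermediate
22 | 5,7-dihydroxy-8-[5-hydroxy-2-(4-hydroxyphenyl)-7-methoxy-4-oxochromen-6-yl]-2-(4-methoxyphenyl)chromen-4-one (CNP0253922.0, racemic axis) | COc1ccc(-c2cc(=O)c3c(O)cc(O)c(-c4c(OC)cc5oc(-c6ccc(O)cc6)cc(=O)c5c4O)c3o2)cc1 | target

**Total step count:** 13
**Longest linear sequence:** 11 steps (3 → 4 → 7 → 8 → 9 → 10 → 16 → 17 → 18 → 20 → 21 → 22; steps 2, 3, 4, 5, 6, 8, 9, 10, 11, 12, 13)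

**Steps most likely to fail**

**Step 8 (rhodium annulation).**
- What may go wrong: cyclometalation may be slow because the phenoxide is crowded by the ortho aryl group and the formyl group by the isopropoxy group. The acyl–rhodium species then has time to lose carbon monoxide, and the ylide has time to be consumed by self-reaction.
- Fallback, from 10 back to 16: excess lithium (4-methoxyphenyl)acetylide is added to 10 (4-ethynylanisole, n-BuLi, THF, −78 °C; the first equivalent deprotonates the phenol). This should give racemic 1-{3-[4-(benzyloxy)-2,6-dimethoxyphenyl]-2-hydroxy-4,6-diisopropoxyphenyl}-3-(4-methoxyphenyl)prop-2-yn-1-ol F1.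
- F1 is oxidised at once with MnO2 in CH2Cl2 to 1-{3-[4-(benzyloxy)-2,6-dimethoxyphenyl]-2-hydroxy-4,6-diisopropoxyphenyl}-3-(4-methoxyphenyl)prop-2-yn-1-one F2.
- DMAP-catalysed 6-endo-dig oxa-Michael closure of F2 in DMF, through the same C8a hydroxyl, comes back to the route at 16.

**Step 5 (Pinhey arylation).**
- What may go wrong: ligand coupling between two crowded partners may be sluggish. A second arylation of the product and oxidation of the electron-rich phenol by tetravalent lead could then compete.
- Fallback, from 2 back to 9: iodination of 2 with NIS in MeCN at 0 °C should go to the less hindered ortho carbon and give 2-iodo-3,5-diisopropoxyphenol F3. It is separated from any symmetric para isomer.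
- Suzuki–Miyaura coupling of F3 with boronic acid 7 (Pd(OAc)2, SPhos, K3PO4, toluene–water, 100 °C) comes back to the route at 9.

**Step 9 (Friedel–Crafts acetylation).**
- What may go wrong: acylation at a carbon flanked by two alkoxy groups may be slow. Long exposure to acid would then cause loss or migration of the benzyl group and cleavage of the peri isopropyl ether.
- Fallback, from 16 back to 17: mono-iodination of 16 with NIS (1 equiv, CH2Cl2–MeCN, 0 °C) should give 8-[4-(benzyloxy)-3-iodo-2,6-dimethoxyphenyl]-5,7-diisopropoxy-2-(4-methoxyphenyl)chromen-4-one F4.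
- Stille coupling of F4 with tributyl(1-ethoxyvinyl)stannane (PdCl2(PPh3)2, toluene, 100 °C) should give 8-[4-(benzyloxy)-3-(1-ethoxyvinyl)-2,6-dimethoxyphenyl]-5,7-diisopropoxy-2-(4-methoxyphenyl)chromen-4-one F5.
- Brief treatment of F5 with 1 M HCl in THF hydrolyses the enol ether and comes back to the route at 17.

**Further compounds**
F1 | step 8 | 1-{3-[4-(benzyloxy)-2,6-dimethoxyphenyl]-2-hydroxy-4,6-diisopropoxyphenyl}-3-(4-methoxyphenyl)prop-2-yn-1-ol (racemic) | COc1ccc(C#CC(O)c2c(O)c(-c3c(OC)cc(OCc4ccccc4)cc3OC)c(OC(C)C)cc2OC(C)C)cc1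
F2 | step 8 | 1-{3-[4-(benzyloxy)-2,6-dimethoxyphenyl]-2-hydroxy-4,6-diisopropoxyphenyl}-3-(4-methoxyphenyl)prop-2-yn-1-one | COc1ccc(C#CC(=O)c2c(O)c(-c3c(OC)cc(OCc4ccccc4)cc3OC)c(OC(C)C)cc2OC(C)C)cc1
F3 | step 5 | 2-iodo-3,5-diisopropoxyphenol | CC(C)Oc1cc(O)c(I)c(OC(C)C)c1
F4 | step 9 | 8-[4-(benzyloxy)-3-iodo-2,6-dimethoxyphenyl]-5,7-diisopropoxy-2-(4-methoxyphenyl)chromen-4-one (racemic axis) | COc1ccc(-c2cc(=O)c3c(OC(C)C)cc(OC(C)C)c(-c4c(OC)c(I)c(OCc5ccccc5)cc4OC)c3o2)cc1
F5 | step 9 | 8-[4-(benzyloxy)-3-(1-ethoxyvinyl)-2,6-dimethoxyphenyl]-5,7-diisopropoxy-2-(4-methoxyphenyl)chromen-4-one (racemic axis) | COc1ccc(-c2cc(=O)c3c(OC(C)C)cc(OC(C)C)c(-c4c(OC)c(C(=C)OCC)c(OCc5ccccc5)cc4OC)c3o2)cc1
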